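**Retrosynthetic overview**

1. Eryvarin Q (27) comes from 25 by cleavage of the C6 silyl ether and then of the two ring B methoxymethyl ethers.
2. The strategy rests on one feature: ring A atoms C4 to C7 sit on the C3a–C7a edge of a furan that already carries the ring B aryl group at C2 and the formyl group at C3. Ring A is therefore cut at C4–C5 and C6–C7 into the furan-fused pyran-2-one 23 (diene termini C4 and C7, C7 already prenylated) and the siloxyacetylene 22 (C5 and C6, with the C6 oxygen); CO2 is lost.
3. Pyranone 23 is the dehydration product of formyl acid 18, which comes from furan triester 11 by selective saponification, α-prenylation, ester reduction and oxidation.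
4. The furan ring is cut by a Feist–Benary disconnection into chloro keto ester 8 (Darzens product of ring B aldehyde 5) and dimethyl 3-oxopentanedioate 9; aldehyde 5 comes from 2,4-dihydroxybenzaldehyde by bromination, protection and Stille prenylation.
5. Order of ring formation: ring B is bought, the furan ring is made in step 5, ring A is made last in step 11.

Key step: step 11

Assumption (remark on the chemistry): siloxyalkyne 22 is prepared (step 10) and not bought; compounds 8 and 15 to 18 are racemic because their single stereocentre is erased in steps 5 and 11. Throughout, Ar = 2,4-bis(methoxymethoxy)-5-(3-methylbut-2-en-1-yl)phenyl and prenyl = 3-methylbut-2-en-1-yl.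

**Route**

Step 1
Reactants: 1 2,4-dihydroxybenzaldehyde
Product: 2 5-bromo-2,4-dihydroxybenzaldehyde
Conditions: Br2 (1.0 equiv), AcOH, 15 °C → rt
Reagents that add atoms: bromine, BrBr
Why: Electrophilic aromatic bromination should go to C5, which is para to the 2-hydroxyl and ortho to the 4-hydroxyl and less hindered than C3 between the two hydroxyls.

Step 2
Reactants: 2 5-bromo-2,4-dihydroxybenzaldehyde
Product: 3 5-bromo-2,4-bis(methoxymethoxy)benzaldehyde
Conditions: NaH (2.5 equiv), MOMCl (2.6 equiv), DMF, 0 °C → rt
Reagents that add atoms: chloromethyl methyl ether, COCCl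
Why: O-Alkylation of both phenoxides (Williamson-type acetal formation) should protect the two hydroxyls, NaH being strong enough to convert the hydrogen-bonded 2-hydroxyl as well.

Step 3
Reactants: 3 5-bromo-2,4-bis(methoxymethoxy)benzaldehyde; 4 tributyl(3-methylbut-2-en-1-yl)stannane
Product: 5 2,4-bis(methoxymethoxy)-5-(3-methylbut-2-en-1-yl)benzaldehyde
Conditions: Pd(PPh3)4 (5 mol %), DMF, 95 °C
Reagents that add atoms: tributyl(3-methylbut-2-en-1-yl)stannane (4), CCCC[Sn](CCCC)(CCCC)CC=C(C)C
Why: Stille cross-coupling (oxidative addition of zerovalent palladium into the aryl bromide, transmetalation from the allylic stannane, reductive elimination) should give the linear prenyl arene and leaves the aldehyde and the acetals untouched.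

Step 4
Reactants: 5 2,4-bis(methoxymethoxy)-5-(3-methylbut-2-en-1-yl)benzaldehyde; 6 methyl dichloroacetate
Product: 8 methyl 3-Ar-3-chloro-2-oxopropanoate (racemic), via chloroglycidic ester 7 (not isolated)
Conditions: NaOMe (1.1 equiv), THF, −20 °C → rt
Reagents that add atoms: methyl dichloroacetate (6), COC(=O)C(Cl)Cl
Why: Darzens condensation gives the α-chloroglycidic ester 7, which opens at the benzylic carbon (cation stabilised by the ortho and para oxygen atoms) with chloride return to the β-chloro-α-keto ester; the new stereocentre is racemic and is removed in step 5.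

Step 5
Reactants: 8 methyl 3-Ar-3-chloro-2-oxopropanoate; 9 dimethyl 3-oxopentanedioate
Product: 11 dimethyl 2-Ar-5-(2-methoxy-2-oxoethyl)furan-3,4-dicarboxylate, via hydroxydihydrofuran 10 (not isolated)
Conditions: 2,6-lutidine, THF, 0 → 45 °C; then MsCl, Et3N, CH2Cl2, 0 °C → rt
Reagents that add atoms: dimethyl 3-oxopentanedioate (9), COC(=O)CC(=O)CC(=O)OC
Why: Feist–Benary furan synthesis, in which the active methylene of 9 adds to the very electrophilic keto group of 8, the enol oxygen displaces the benzylic chloride to give 10, and mesylation of the tertiary alcohol with elimination aromatises the ring, so that the aryl group ends next to the ring oxygen and the acetate chain on the other α-carbon.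

Step 6
Reactants: 11 dimethyl 2-Ar-5-(2-methoxy-2-oxoethyl)furan-3,4-dicarboxylate
Product: 12 [5-Ar-3,4-bis(methoxycarbonyl)furan-2-yl]acetic acid
Conditions: LiOH·H2O (1.05 equiv), THF/H2O, 0 °C; then 1 M HCl to pH 4 at 0 °C
Reagents that add atoms: lithium hydroxide, [Li+].[OH-]
Why: Chemoselective saponification, since the unhindered aliphatic ester of the acetate chain is hydrolysed much faster than the two conjugated, flanked furan esters, as in the monohydrolysis of homophthalate diesters.

Step 7
Reactants: 12 [5-Ar-3,4-bis(methoxycarbonyl)furan-2-yl]acetic acid; 13 prenyl bromide (1-bromo-3-methylbut-2-ene)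
Product: 15 2-[5-Ar-3,4-bis(methoxycarbonyl)furan-2-yl]-5-methylhex-4-enoic acid (racemic), via dilithium enediolate 14 (not isolated)
Conditions: LiN(i-Pr)2 (2.2 equiv), THF, −78 °C; then 13 (1.05 equiv), −78 → −20 °C; 1 M HCl work-up at 0 °C
Reagents that add atoms: prenyl bromide (13), CC(C)=CCBr
Why: Alkylation of a carboxylic acid dianion, in which the α-carbanion of 14 (stabilised by the carboxylate and by conjugation through the furan into the C3 ester) is C-alkylated by the allylic bromide in an SN2 reaction; the new stereocentre forms racemic and becomes sp2 in step 11.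

Step 8
Reactants: 15 2-[5-Ar-3,4-bis(methoxycarbonyl)furan-2-yl]-5-methylhex-4-enoic acid
Product: 17 2-[5-Ar-3,4-bis(hydroxymethyl)furan-2-yl]-5-methylhex-4-enoic acid (racemic), via lithium carboxylate 16 (not isolated)
Conditions: LiOMe (1.0 equiv), THF/MeOH, 0 °C; then LiBH4 (4 equiv), 0 → 45 °C; cold 0.5 M HCl to pH 5, used at once
Reagents that add atoms: none
Why: Chemoselective hydride reduction, in which LiBH4 reduces the two methyl esters to primary alcohols but not the carboxylate salt or the trisubstituted alkenes; forming the salt first prevents release of borane, and the cold work-up at pH 5 keeps the δ-hydroxy acid from lactonising before step 9.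

Step 9
Reactants: 17 2-[5-Ar-3,4-bis(hydroxymethyl)furan-2-yl]-5-methylhex-4-enoic acid
Product: 18 2-(5-Ar-3,4-diformylfuran-2-yl)-5-methylhex-4-enoic acid (racemic)
Conditions: Dess–Martin periodinane (2.4 equiv), pyridine, CH2Cl2, 0 °C → rt
Reagents that add atoms: none
Why: Dess–Martin oxidation should convert both furylmethanols into aldehydes without over-oxidation, tolerates the free carboxylic acid, and is fast enough to outrun lactonisation while pyridine buffers the acetic acid that forms.

Step 10
Reactants: 19 acetylene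
Product: 22 (ethynyloxy)triisopropylsilane, via lithium acetylide 20 (not isolated), via lithium ethynolate 21 (not isolated)
Conditions: n-BuLi (1.0 equiv), THF, −78 °C; t-BuOOLi (from t-BuOOH and n-BuLi, THF, −78 °C), −78 → −20 °C; i-Pr3SiOTf, −78 → 0 °C
Reagents that add atoms: tert-butyl hydroperoxide, CC(C)(C)OO; triisopropylsilyl trifluoromethanesulfonate, CC(C)[Si](OS(=O)(=O)C(F)(F)F)(C(C)C)C(C)C
Why: Oxidation of a lithium acetylide by lithium tert-butyl peroxide (oxygen transfer to carbon) gives the ynolate, and the bulky, hard silyl triflate silylates ynolates on oxygen, which is the established way from terminal alkynes to triisopropylsilyl ynol ethers.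

Step 11
Reactants: 18 2-(5-Ar-3,4-diformylfuran-2-yl)-5-methylhex-4-enoic acid; 22 (ethynyloxy)triisopropylsilane
Product: 25 2-Ar-7-prenyl-6-[(triisopropylsilyl)oxy]-1-benzofuran-3-carbaldehyde, via furopyranone 23 (not isolated), via bridged lactone 24 (not isolated)
Conditions: i-PrN=C=N-i-Pr (1.2 equiv), toluene, 0 °C → rt; then 22 (3 equiv), 80 °C
Reagents that add atoms: (ethynyloxy)triisopropylsilane (22), C#CO[Si](C(C)C)(C(C)C)C(C)C
Why: Proposed new method: the carbodiimide activates the carboxyl group of 18, the oxygen of the neighbouring formyl group closes onto the activated acyl carbon and loss of the α-proton gives the furan-fused pyran-2-one 23, a lactone-bridged furan-2,3-quinodimethane, whose diene termini C4 and C7 add the siloxyalkyne 22 to give the bridged lactone 24, which loses CO2 by retro-(4+2) cleavage. The closest known reaction type is the formation of 2-benzopyran-3-ones from o-acylarylacetic acids, and of pyrano[3,4-b]indol-3-ones, followed by Diels–Alder addition of alkynes and CO2 loss to give naphthalenes and carbazoles; a furan-fused pyranone with a siloxyalkyne partner has not been shown. Ring A is closed by an intermolecular (4+2) cycloaddition that forms C4–C5 and C6–C7 in one operation, and the CO2 extrusion is driven by the gain of benzene and furan aromaticity. No stereocentre remains, because the racemic α-carbon of 18 becomes the sp2 carbon C7 and the bridgehead centres of 24 disappear with the CO2. The step needs the nucleophilic CH terminus of 22 to bond to C4 (the oxygen-bearing, electrophilic diene terminus, made more electron-poor by the C3 formyl group) and its silyloxy carbon to bond to the prenyl-bearing C7, which the matched polarity of the two partners secures. It also needs only the formyl group beside the acid chain to react, which holds because the other formyl group cannot reach the acid, and the acid is consumed by the carbodiimide before 22 is added so that the ynol ether never meets a free carboxylic acid.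

Step 12
Reactants: 25 2-Ar-7-prenyl-6-[(triisopropylsilyl)oxy]-1-benzofuran-3-carbaldehyde
Product: 26 2-Ar-6-hydroxy-7-prenyl-1-benzofuran-3-carbaldehyde
Conditions: Bu4NF (1.1 equiv), THF, 0 °C; aq. NH4Cl
Reagents that add atoms: none
Why: Fluoride-induced cleavage of the aryl silyl ether (Si–F bond formation) should free the C6 phenol without touching the acetals, the aldehyde or the prenyl groups.

Step 13
Reactants: 26 2-Ar-6-hydroxy-7-prenyl-1-benzofuran-3-carbaldehyde
Product: 27 eryvarin Q, 2-[2,4-dihydroxy-5-(3-methylbut-2-en-1-yl)phenyl]-6-hydroxy-7-(3-methylbut-2-en-1-yl)-1-benzofuran-3-carbaldehyde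
Conditions: 3 M aq. HCl/MeOH (1:10), 40 °C, short reaction time
Reagents that add atoms: none
Why: Acid-catalysed transacetalisation of the two methoxymethyl ethers to methanol should free the ring B phenols, and mild acid with a short reaction time is chosen because prenyl groups ortho to free phenols can cyclise to chromans under stronger acid.

**Compound list**

1 | 2,4-dihydroxybenzaldehyde | O=Cc1ccc(O)cc1O | starting material
2 | 5-bromo-2,4-dihydroxybenzaldehyde | O=Cc1cc(Br)c(O)cc1O | intermediate
3 | 5-bromo-2,4-bis(methoxymethoxy)benzaldehyde | O=Cc1cc(Br)c(OCOC)cc1OCOC | intermediate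
4 | tributyl(3-methylbut-2-en-1-yl)stannane | CCCC[Sn](CCCC)(CCCC)CC=C(C)C | starting material
5 | 2,4-bis(methoxymethoxy)-5-(3-methylbut-2-en-1-yl)benzaldehyde | O=Cc1cc(CC=C(C)C)c(OCOC)cc1OCOC | intermediate
6 | methyl dichloroacetate | COC(=O)C(Cl)Cl | starting material
7 | methyl 3-Ar-2-chlorooxirane-2-carboxylate (racemic diastereomer mixture, not isolated) | COC(=O)C1(Cl)OC1c1cc(CC=C(C)C)c(OCOC)cc1OCOC | intermediate
8 | methyl 3-Ar-3-chloro-2-oxopropanoate (racemic) | COC(=O)C(=O)C(Cl)c1cc(CC=C(C)C)c(OCOC)cc1OCOC | intermediate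
9 | dimethyl 3-oxopentanedioate | COC(=O)CC(=O)CC(=O)OC | starting material
10 | dimethyl 5-Ar-4-hydroxy-2-(2-methoxy-2-oxoethyl)-4,5-dihydrofuran-3,4-dicarboxylate (racemic diastereomer mixture, not isolated) | COC(=O)CC1=C(C(=O)OC)C(O)(C(=O)OC)C(c2cc(CC=C(C)C)c(OCOC)cc2OCOC)O1 | intermediate
11 | dimethyl 2-Ar-5-(2-methoxy-2-oxoethyl)furan-3,4-dicarboxylate | COC(=O)Cc1oc(-c2cc(CC=C(C)C)c(OCOC)cc2OCOC)c(C(=O)OC)c1C(=O)OC | intermediate
12 | [5-Ar-3,4-bis(methoxycarbonyl)furan-2-yl]acetic acid | OC(=O)Cc1oc(-c2cc(CC=C(C)C)c(OCOC)cc2OCOC)c(C(=O)OC)c1C(=O)OC | intermediate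
13 | prenyl bromide (1-bromo-3-methylbut-2-ene) | CC(C)=CCBr | starting material
14 | dilithium salt of 12, carboxylate and α-carbanion (not isolated) | [Li+].[Li+].[O-]C(=O)[CH-]c1oc(-c2cc(CC=C(C)C)c(OCOC)cc2OCOC)c(C(=O)OC)c1C(=O)OC | intermediate
15 | 2-[5-Ar-3,4-bis(methoxycarbonyl)furan-2-yl]-5-methylhex-4-enoic acid (racemic) | CC(C)=CCC(C(=O)O)c1oc(-c2cc(CC=C(C)C)c(OCOC)cc2OCOC)c(C(=O)OC)c1C(=O)OC | intermediate
16 | lithium salt of 15 (racemic, not isolated) | [Li+].CC(C)=CCC(C(=O)[O-])c1oc(-c2cc(CC=C(C)C)c(OCOC)cc2OCOC)c(C(=O)OC)c1C(=O)OC | intermediate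
17 | 2-[5-Ar-3,4-bis(hydroxymethyl)furan-2-yl]-5-methylhex-4-enoic acid (racemic) | CC(C)=CCC(C(=O)O)c1oc(-c2cc(CC=C(C)C)c(OCOC)cc2OCOC)c(CO)c1CO | intermediate
18 | 2-(5-Ar-3,4-diformylfuran-2-yl)-5-methylhex-4-enoic acid (racemic) | CC(C)=CCC(C(=O)O)c1oc(-c2cc(CC=C(C)C)c(OCOC)cc2OCOC)c(C=O)c1C=O | intermediate
19 | acetylene | C#C | starting material
20 | lithium acetylide (not isolated) | [Li+].[C-]#C | intermediate
21 | lithium ethynolate (not isolated) | [Li+].[O-]C#C | intermediate
22 | (ethynyloxy)triisopropylsilane | C#CO[Si](C(C)C)(C(C)C)C(C)C | intermediate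
23 | 2-Ar-6-oxo-7-prenyl-6H-furo[3,2-c]pyran-3-carbaldehyde (not isolated) | O=CC1=C(c2cc(CC=C(C)C)c(OCOC)cc2OCOC)OC2=C(CC=C(C)C)C(=O)OC=C12 | intermediate
24 | bridged lactone from addition of 22 across C4 and C7 of 23, CH at C5 and silyloxy carbon at C6, O–C(=O) bridge retained (racemic, not isolated) | O=Cc1c(-c3cc(CC=C(C)C)c(OCOC)cc3OCOC)oc2c1C1C=C(O[Si](C(C)C)(C(C)C)C(C)C)C2(CC=C(C)C)C(=O)O1 | intermediate
25 | 2-Ar-7-prenyl-6-[(triisopropylsilyl)oxy]-1-benzofuran-3-carbaldehyde | O=Cc1c(-c2cc(CC=C(C)C)c(OCOC)cc2OCOC)oc2c(CC=C(C)C)c(O[Si](C(C)C)(C(C)C)C(C)C)ccc12 | intermediate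
26 | 2-Ar-6-hydroxy-7-prenyl-1-benzofuran-3-carbaldehyde | O=Cc1c(-c2cc(CC=C(C)C)c(OCOC)cc2OCOC)oc2c(CC=C(C)C)c(O)ccc12 | intermediate
27 | eryvarin Q | CC(C)=CCc1cc(-c2oc3c(CC=C(C)C)c(O)ccc3c2C=O)c(O)cc1O | target

**Step count**

Total: 13 steps. Longest linear sequence: 12 steps (steps 1 to 9 and 11 to 13); step 10 is a one-step side branch.

**The three steps most likely to fail**

Step 11 (proposed new method). The activated acid may rearrange to an N-acylurea, the furopyranone may dimerise before it meets the alkyne or be too stabilised to add it, the ynol ether may add to an aldehyde in a (2+2) sense, or 22 may isomerise to a silylketene on heating. The fallback uses known chemistry only, sets out from aldehyde 5 and comes back at 25. Aldehyde 5 is homologated with dimethyl (1-diazo-2-oxopropyl)phosphonate and K2CO3 in MeOH (Ohira–Bestmann reaction) to 1-ethynyl-2,4-bis(methoxymethoxy)-5-(3-methylbut-2-en-1-yl)benzene F1. Ring A is brought in ready-made: resorcinol is converted with NaH and chloromethyl methyl ether into 1,3-bis(methoxymethoxy)benzene F2, which is lithiated between the two acetal groups (n-BuLi, THF, 0 °C) and prenylated with 13 in the presence of CuBr·SMe2 to give 1,3-bis(methoxymethoxy)-2-(3-methylbut-2-en-1-yl)benzene F3. HCl in MeOH frees 2-(3-methylbut-2-en-1-yl)benzene-1,3-diol F4, and I2 with NaHCO3 in aqueous THF at 0 °C iodinates it to 4-iodo-2-(3-methylbut-2-en-1-yl)benzene-1,3-diol F5. Sonogashira coupling of F5 with F1 (PdCl2(PPh3)2, CuI, Et3N, DMF, 60 °C), with cyclisation of the o-alkynylphenol in the same flask through the hydroxyl next to iodine, should give 2-Ar-7-prenyl-1-benzofuran-6-ol F6. Silylation (i-Pr3SiCl, imidazole, DMF) gives 2-Ar-7-prenyl-6-[(triisopropylsilyl)oxy]-1-benzofuran F7, and Vilsmeier–Haack formylation (POCl3, DMF, 0 → 40 °C, then aq. NaOAc) at C3, the enol-ether carbon of the 2-arylbenzofuran, gives 25.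

Step 10. Monolithium acetylide may disproportionate to insoluble dilithium acetylide before oxygen transfer, and the unsubstituted ynolate may be silylated on carbon to give a silylketene. The fallback replaces the silyl ynol ether by an alkoxyacetylene that needs neither acetylide oxidation nor ynolate silylation; it sets out from 18 and comes back at 26. 2-(Trimethylsilyl)ethanol is added to trichloroethylene with KH in THF to give (E)-[2-(1,2-dichloroethenyloxy)ethyl]trimethylsilane F8, and n-BuLi (2.2 equiv, −78 °C) followed by MeOH gives [2-(ethynyloxy)ethyl]trimethylsilane F9. Under the conditions of step 11, 18 and F9 should give 2-Ar-7-prenyl-6-[2-(trimethylsilyl)ethoxy]-1-benzofuran-3-carbaldehyde F10, whose silylethyl ether is cleaved by Bu4NF in DMF at 60 °C with loss of ethene to give 26.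

Step 8. The δ-hydroxy acid may lactonise during acidification or concentration (C3 hydroxymethyl group onto the side-chain carboxyl), which would withdraw that carbon from the oxidation of step 9. The fallback masks the carboxyl group before any acid is added; it sets out from 15 and comes back at 18. After the LiBH4 reduction the mixture is not acidified, the solvent is exchanged for DMF and the carboxylate is alkylated with MeI to give methyl 2-[5-Ar-3,4-bis(hydroxymethyl)furan-2-yl]-5-methylhex-4-enoate F11. Dess–Martin oxidation gives methyl 2-(5-Ar-3,4-diformylfuran-2-yl)-5-methylhex-4-enoate F12, and LiOH in aqueous THF at 0 °C, which the non-enolisable aldehydes tolerate, gives 18.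

**Further compounds**

F1 | step 11 | 1-ethynyl-2,4-bis(methoxymethoxy)-5-(3-methylbut-2-en-1-yl)benzene | C#Cc1cc(CC=C(C)C)c(OCOC)cc1OCOC
F2 | step 11 | 1,3-bis(methoxymethoxy)benzene | COCOc1cccc(OCOC)c1
F3 | step 11 | 1,3-bis(methoxymethoxy)-2-(3-methylbut-2-en-1-yl)benzene | COCOc1cccc(OCOC)c1CC=C(C)C
F4 | step 11 | 2-(3-methylbut-2-en-1-yl)benzene-1,3-diol | Oc1cccc(O)c1CC=C(C)C
F5 | step 11 | 4-iodo-2-(3-methylbut-2-en-1-yl)benzene-1,3-diol | Oc1ccc(I)c(O)c1CC=C(C)C
F6 | step 11 | 2-Ar-7-prenyl-1-benzofuran-6-ol | Oc1ccc2cc(-c3cc(CC=C(C)C)c(OCOC)cc3OCOC)oc2c1CC=C(C)C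
F7 | step 11 | 2-Ar-7-prenyl-6-[(triisopropylsilyl)oxy]-1-benzofuran | CC(C)[Si](Oc1ccc2cc(-c3cc(CC=C(C)C)c(OCOC)cc3OCOC)oc2c1CC=C(C)C)(C(C)C)C(C)C
F8 | step 10 | (E)-[2-(1,2-dichloroethenyloxy)ethyl]trimethylsilane | Cl/C=C(/Cl)OCC[Si](C)(C)C
F9 | step 10 | [2-(ethynyloxy)ethyl]trimethylsilane | C#COCC[Si](C)(C)C
F10 | step 10 | 2-Ar-7-prenyl-6-[2-(trimethylsilyl)ethoxy]-1-benzofuran-3-carbaldehyde | O=Cc1c(-c2cc(CC=C(C)C)c(OCOC)cc2OCOC)oc2c(CC=C(C)C)c(OCC[Si](C)(C)C)ccc12
F11 | step 8 | methyl 2-[5-Ar-3,4-bis(hydroxymethyl)furan-2-yl]-5-methylhex-4-enoate (racemic) | COC(=O)C(CC=C(C)C)c1oc(-c2cc(CC=C(C)C)c(OCOC)cc2OCOC)c(CO)c1CO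
F12 | step 8 | methyl 2-(5-Ar-3,4-diformylfuran-2-yl)-5-methylhex-4-enoate (racemic) | COC(=O)C(CC=C(C)C)c1oc(-c2cc(CC=C(C)C)c(OCOC)cc2OCOC)c(C=O)c1C=O
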